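The midnight run cannot turn more than its whole charge of starting material into product, because each product takes one of each partner and the 80.0 mM of starting material is outnumbered by the 88.0 mM of partner; starting material is the limiting reagent, and the ceiling is 100% of the charge.

| flask | starting material | partner | time |
|---|---|---|---|
| autumn | 80.0 mM | 88.0 mM |  |
| spring | 32.0 mM | 40.0 mM |  |
| summer | 120 mM | 88.0 mM |  |
| midnight | 80.0 mM | 88.0 mM | 120 min |

- autumn run (time / min: [product] / mM): 6.2: 12.14; 12: 21.43; 19: 31.40; 25: 37.90; 31: 43.91; 38: 49.13; 44: 53.46; 50: 56.76
- spring run (time / min: [product] / mM): 6.2: 3.63; 12: 6.09; 19: 9.24; 25: 11.58; 31: 13.59; 38: 15.47; 44: 16.79; 50: 18.75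
- summer run (time / min: [product] / mM): 6.2: 15.60; 12: 27.94; 19: 39.94; 25: 48.86; 31: 56.03; 38: 62.49; 44: 67.25; 50: 70.28

(readings scatter by 0.2 mM)

- Overall: starting material + partner -> product.
- Constant volume, constant temperature.
- The analysis sees a species whether free or bound.
- "The second partner" is partner.
- An order is taken over about fifteen percent of the charge, up and down.

- how the opening rate goes with [starting material] round the charge of the autumn run: the exponent of the rate at two percent of starting material gone to product (one fixed amount of product, the same in the runs compared)
- how the opening rate goes with [partner] round the charge of the autumn run: the exponent of the rate at two percent of starting material gone to product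
- the spring run starts with 48.0 mM less of starting material and of partner than the autumn run, and with no product. Compared where both hold the same amount of starting material, once fifteen percent of what the spring run was charged with has turned into product, is the spring run faster, slower or alike (within a tenth)?
- product in the midnight run at 120 min, as a share of the starting material charged

The summer run looks nearly the same, with equal partner, but there partner is the limiting reagent, so its ceiling is 73.3% of its starting material. At 50 min the summer run stands at 79.9% of its ceiling and the autumn run, whose charge is the midnight charge, at 70.9% of its own.

The midnight question is how fast the last of the charge goes, and the partner surplus is too small to make this a pseudo-first-order tail. So I work in fractions of the starting charge: s is the starting material left, s + e the partner left, e the surplus, and a the partner charged. The clock below gains one fixed amount per minute if the rate goes as the product of the two fractions.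

c = ln[(s + e)/(a·s)]/e, with a = 1.10 and e = 0.100

Autumn, s: 0.848 at 6.2 min, 0.386 at 38 min, 0.291 at 50 min

Autumn, c: 0.161, 1.35, 2.01

The clock runs at 0.0260 min⁻¹ over the opening stretch, but the late slope of the clock, which I call the closing constant, is 0.0545 min⁻¹, twice that. I carry the closing constant forward to 120 min, as my own reckoning:

c = 5.82, so s = e/(a·exp(e·c) − 1) = 0.103, and product = 89.7% of the charge

The forecast gives 90% by the same kind of line, “Integrating from 50 min” with a late rate constant. It also gives 0.66 and 0.68 for the orders, and calls the spring run slower.

The flask gives 91.7%, orders of 0.73 and 0.67, and a spring run that is slower.

    starting material + partner → product + by-product (1.038 L mol⁻¹ min⁻¹)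
    starting material + partner + product → 2 product (5.292 L² mol⁻² min⁻¹)
    starting material + partner ⇌ idle substrate-reagent adduct, settled at all times (19.60 L mol⁻¹)

The spring run, holding the same starting material as the autumn run but without the 48.0 mM of product already made there, runs at 0.81 of the autumn rate. Reaching 91.7% puts s at 8.31% of the charge, which asks the clock for 0.0706 min⁻¹ after 50 min, above the closing constant by a factor of 1.30. Scaled to the summer charge and started from its 25 min reading, the closing constant puts half of that starting material at 32.6 min, earlier than the 35.1 min of the summer run.

The numbers in the tables were generated by integration on assumed constants, noise included.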